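The oxolane (O1, C2H2, C3 carbinol, C4, C5 aryl-bearing) is disconnected at O1–C5, the bond from the ring oxygen to the benzylic carbon. C5 is carried at the ketone level as a 1,3-dithiane, which first acts as acyl anion to forge C4–C5 on a chiral butenolide. In the key step the acyclic dithiane triol 20 is unmasked, the C2 hydroxyl closes onto C5 and Et3SiH reduces the oxocarbenium ion in the same operation. The step exploits the para oxygen of the dihydrobenzofuran ring, which stabilises the C5 cation, and the cis C3-arylmethyl and C4-hydroxymethyl groups, which send hydride to the opposite face and give the all-cis oxolane.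

Key step: step 14

Abbreviations: TIPS = triisopropylsilyl; G = 3-methoxy-4-(triisopropylsilyloxy)phenyl; BF = (2R,3R)-7-methoxy-2-G-3-[(triisopropylsilyloxy)methyl]-2,3-dihydro-1-benzofuran-5-yl; Men = (1R,2S,5R)-menthyl.

Assumption: Rh2(S-PTTL)4 is taken to give the (2R,3S) ester 10 (if its sense of induction is the opposite, Rh2(R-PTTL)4 is used with no other change), and butenolide 14 is taken as a catalogue chemical.

Step 1
Reactants: 1 vanillin
Product: 2 3-methoxy-4-(triisopropylsilyloxy)benzaldehyde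
Conditions: TIPSCl, imidazole, DMF, rt
Reagents that add atoms: triisopropylsilyl chloride, CC(C)[Si](Cl)(C(C)C)C(C)C
Why: Imidazole-promoted O-silylation of the phenol; the bulky TIPS ether is chosen to withstand the carbonate, organolithium and hydride steps that follow.

Step 2
Reactants: 2 3-methoxy-4-(triisopropylsilyloxy)benzaldehyde
Product: 3 [3-methoxy-4-(triisopropylsilyloxy)phenyl]methanol
Conditions: NaBH4, MeOH, 0 °C
Reagents that add atoms: none
Why: Borohydride reduction of the aldehyde to the benzylic alcohol, with the aryl silyl ether untouched at 0 °C.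

Step 3
Reactants: 3 [3-methoxy-4-(triisopropylsilyloxy)phenyl]methanol
Product: 4 3-methoxy-4-(triisopropylsilyloxy)benzyl bromide
Conditions: PBr3, pyridine (cat.), Et2O, 0 °C; used crude
Reagents that add atoms: phosphorus tribromide, BrP(Br)Br
Why: Bromide displaces the phosphite ester of the electron-rich benzylic alcohol at low temperature, where the silyl ether should survive.

Step 4
Reactants: 5 5-iodovanillin (4-hydroxy-3-iodo-5-methoxybenzaldehyde); 4 3-methoxy-4-(triisopropylsilyloxy)benzyl bromide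
Product: 6 3-iodo-5-methoxy-4-[(G)methoxy]benzaldehyde
Conditions: K2CO3, acetone, 55 °C
Reagents that add atoms: none
Why: Williamson etherification of the acidic, hindered phenol with the reactive benzylic bromide under carbonate conditions mild enough for the aryl TIPS ether.

Step 5
Reactants: 6 3-iodo-5-methoxy-4-[(G)methoxy]benzaldehyde
Product: 7 5-(dimethoxymethyl)-1-iodo-3-methoxy-2-[(G)methoxy]benzene
Conditions: HC(OMe)3, pyridinium p-toluenesulfonate (cat.), MeOH, rt
Reagents that add atoms: trimethyl orthoformate, COC(OC)OC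
Why: Mild acid-catalysed acetalisation masks the aldehyde against the rhodium carbenoid of step 7 and the hydride of step 8, and the acetal is later exchanged directly for the dithiane.

Step 6
Reactants: 7 5-(dimethoxymethyl)-1-iodo-3-methoxy-2-[(G)methoxy]benzene; 8 ethyl diazoacetate
Product: 9 ethyl 2-diazo-2-{5-(dimethoxymethyl)-3-methoxy-2-[(G)methoxy]phenyl}acetate
Conditions: Pd(PPh3)4 (5 mol %), Ag2CO3 (0.5 equiv), Et3N, toluene, rt
Reagents that add atoms: none
Why: Palladium-catalysed cross-coupling of an aryl iodide with the C–H bond of a diazo ester (oxidative addition to zerovalent palladium, deprotonative palladation, reductive elimination) should give the aryl diazoacetate with the diazo group retained.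

Step 7
Reactants: 9 ethyl 2-diazo-2-{5-(dimethoxymethyl)-3-methoxy-2-[(G)methoxy]phenyl}acetate
Product: 10 ethyl (2R,3S)-5-(dimethoxymethyl)-7-methoxy-2-G-2,3-dihydro-1-benzofuran-3-carboxylate (2,3-cis)
Conditions: Rh2(S-PTTL)4 (dirhodium tetrakis[N-phthaloyl-(S)-tert-leucinate], 1 mol %), toluene, −60 °C, high dilution
Reagents that add atoms: none
Why: Intramolecular 1,5 C–H insertion of the donor/acceptor rhodium carbenoid into the benzylic O–CH2 bond closes the dihydrofuran ring; the concerted insertion gives the 2,3-cis ester as kinetic product and the chiral carboxylate ligands set the absolute configuration at C2 and C3.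

Step 8
Reactants: 10 ethyl (2R,3S)-5-(dimethoxymethyl)-7-methoxy-2-G-2,3-dihydro-1-benzofuran-3-carboxylate
Product: 11 [(2R,3R)-5-(dimethoxymethyl)-7-methoxy-2-G-2,3-dihydro-1-benzofuran-3-yl]methanol
Conditions: iBu2AlH (3 equiv), CH2Cl2, −78 °C; potassium sodium tartrate work-up
Reagents that add atoms: none
Why: Hydride reduction of the ester at −78 °C through non-basic aluminium intermediates keeps the cis relationship (the C3 descriptor changes only because the priorities change).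

Step 9
Reactants: 11 [(2R,3R)-5-(dimethoxymethyl)-7-methoxy-2-G-2,3-dihydro-1-benzofuran-3-yl]methanol
Product: 12 BF-CH(OMe)2, the dimethyl acetal of the BF aldehyde
Conditions: TIPSCl, imidazole, 4-(dimethylamino)pyridine (cat.), DMF, rt
Reagents that add atoms: triisopropylsilyl chloride, CC(C)[Si](Cl)(C(C)C)C(C)C
Why: Silylation protects the primary alcohol through the strongly basic steps 11 and 12 and lets all three silyl groups fall together at the end.

Step 10
Reactants: 12 BF-CH(OMe)2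
Product: 13 2-BF-1,3-dithiane
Conditions: HS(CH2)3SH (1.2 equiv), I2 (5 mol %), CH2Cl2, 0 °C to rt
Reagents that add atoms: propane-1,3-dithiol, SCCCS
Why: Iodine-catalysed transthioacetalisation exchanges the dimethyl acetal for the dithiane under conditions too mild to ionise the benzylic C2–O bond of the cis dihydrobenzofuran.

Step 11
Reactants: 13 2-BF-1,3-dithiane; 14 (5R)-5-(Men-oxy)furan-2(5H)-one
Product: 17 (3R,4R,5R)-4-(2-BF-1,3-dithian-2-yl)-3-hydroxy-5-(Men-oxy)oxolan-2-one, via lithiated dithiane 15 (not isolated), via lithium enolate 16 (not isolated)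
Conditions: n-BuLi (1.05 equiv), THF, −78 to −30 °C; 14, −78 °C; (camphorsulfonyl)oxaziridine, −78 °C; AcOH quench
Reagents that add atoms: (10-camphorsulfonyl)oxaziridine (either enantiomer, SMILES without stereodescriptors), CC1(C)C2CCC13CS(=O)(=O)N4OC34C2
Why: Corey–Seebach umpolung: the 2-lithio-1,3-dithiane adds in Michael fashion to the butenolide anti to the menthyloxy group, which sets the future oxolane C4, and the lithium enolate is hydroxylated in the same flask by the N-sulfonyloxaziridine (the carbinol centre formed anti to the dithiane is erased in step 12).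

Step 12
Reactants: 17 (3R,4R,5R)-4-(2-BF-1,3-dithian-2-yl)-3-hydroxy-5-(Men-oxy)oxolan-2-one; 4 3-methoxy-4-(triisopropylsilyloxy)benzyl bromide
Product: 19 (3S,4R,5R)-4-(2-BF-1,3-dithian-2-yl)-3-[(G)methyl]-3-hydroxy-5-(Men-oxy)oxolan-2-one, via dilithium enediolate 18 (not isolated)
Conditions: LiN(iPr)2 (commercial solution, 2.3 equiv), THF/DMPU, −78 °C; 4, −78 to −45 °C; AcOH quench
Reagents that add atoms: none
Why: Fráter–Seebach-type C-alkylation of the dianion of the α-hydroxy lactone; the bromide enters anti to the bulky dithianyl group on the neighbouring carbon, which leaves the hydroxyl cis to it and sets the tertiary carbinol (future oxolane C3).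

Step 13
Reactants: 19 (3S,4R,5R)-4-(2-BF-1,3-dithian-2-yl)-3-[(G)methyl]-3-hydroxy-5-(Men-oxy)oxolan-2-one
Product: 20 (2S,3S)-3-(2-BF-1,3-dithian-2-yl)-2-[(G)methyl]butane-1,2,4-triol
Conditions: LiAlH4, THF, 0 °C to rt; aqueous NaOH work-up
Reagents that add atoms: none
Why: LiAlH4 reduces the lactone carbonyl and, after ring opening and loss of menthoxide from the hemiacetal, the released aldehyde, so both primary alcohols appear and the auxiliary leaves without touching the dithiane or the two stereocentres.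

Step 14
Reactants: 20 (2S,3S)-3-(2-BF-1,3-dithian-2-yl)-2-[(G)methyl]butane-1,2,4-triol
Product: 23 (3S,4R,5R)-5-BF-3-[(G)methyl]-4-(hydroxymethyl)oxolan-3-ol, via keto triol 21 (not isolated), via cyclic hemiketal 22 (not isolated)
Conditions: PhI(OCOCF3)2 (1.5 equiv), MeCN/H2O 9:1, 0 °C, 10 min; extractive work-up, then crude in CH2Cl2 with Et3SiH (5 equiv), BF3·OEt2 (3 equiv), −78 °C, cold quench
Reagents that add atoms: none
Why: PhI(OCOCF3)2 oxidises a dithiane sulfur and water hydrolyses the thionium ion to ketone 21 (oxidative dethioketalisation), whose C1 hydroxyl adds to the carbonyl to give hemiketal 22, so the ring oxygen O1 becomes bound to C5 here; BF3·OEt2 then ionises 22 to the cyclic 5-aryl oxocarbenium ion and Et3SiH delivers hydride to C5. The closest known reaction type is the Lewis acid/silane reductive etherification of γ-hydroxy aryl ketones and their hemiketals, as used for 2-aryl tetrahydrofuran lignans. The ring closure is 5-exo-trig and needs no protecting groups, because the other two hydroxyls could only form oxetanes. The new stereocentre C5 is set by substrate control: hydride enters the planar cation anti to the C4 hydroxymethyl and C3 arylmethyl groups, which lie on one face, and syn to the C3 hydroxyl, so the aryl group ends cis to both carbon substituents (5R). The step needs this kinetic face selectivity, since the 4,5-cis oxolane is the less stable C5 epimer, and it needs the cation to be reduced faster than it loses the C4 proton or is attacked by the electron-rich arylmethyl ring; the two cis substituents that shield one face, the para oxygen that lets the cation form at −78 °C, and excess silane should secure both.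

Step 15
Reactants: 23 (3S,4R,5R)-5-BF-3-[(G)methyl]-4-(hydroxymethyl)oxolan-3-ol
Product: 24 (3S,4R,5R)-5-[(2R,3R)-2-(4-hydroxy-3-methoxyphenyl)-3-(hydroxymethyl)-7-methoxy-2,3-dihydro-1-benzofuran-5-yl]-3-[(4-hydroxy-3-methoxyphenyl)methyl]-4-(hydroxymethyl)oxolan-3-ol (target)
Conditions: Bu4NF (4 equiv), AcOH (4 equiv), THF, 0 °C to rt
Reagents that add atoms: none
Why: Fluoride cleaves the two aryl and one alkyl Si–O bonds, and the acetic acid buffer keeps the phenols protonated so that neither benzylic ether can open through a quinone methide.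

Compound list
1 | vanillin | COc1cc(C=O)ccc1O | starting material
2 | 3-methoxy-4-(triisopropylsilyloxy)benzaldehyde | COc1cc(C=O)ccc1O[Si](C(C)C)(C(C)C)C(C)C | intermediate
3 | [3-methoxy-4-(triisopropylsilyloxy)phenyl]methanol | COc1cc(CO)ccc1O[Si](C(C)C)(C(C)C)C(C)C | intermediate
4 | 3-methoxy-4-(triisopropylsilyloxy)benzyl bromide | COc1cc(CBr)ccc1O[Si](C(C)C)(C(C)C)C(C)C | intermediate
5 | 5-iodovanillin | COc1cc(C=O)cc(I)c1O | starting material
6 | 3-iodo-5-methoxy-4-[(G)methoxy]benzaldehyde | COc1cc(C=O)cc(I)c1OCc1ccc(O[Si](C(C)C)(C(C)C)C(C)C)c(OC)c1 | intermediate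
7 | 5-(dimethoxymethyl)-1-iodo-3-methoxy-2-[(G)methoxy]benzene | COc1cc(C(OC)OC)cc(I)c1OCc1ccc(O[Si](C(C)C)(C(C)C)C(C)C)c(OC)c1 | intermediate
8 | ethyl diazoacetate | CCOC(=O)C=[N+]=[N-] | starting material
9 | ethyl 2-diazo-2-{5-(dimethoxymethyl)-3-methoxy-2-[(G)methoxy]phenyl}acetate | CCOC(=O)C(=[N+]=[N-])c1cc(C(OC)OC)cc(OC)c1OCc1ccc(O[Si](C(C)C)(C(C)C)C(C)C)c(OC)c1 | intermediate
10 | ethyl (2R,3S)-5-(dimethoxymethyl)-7-methoxy-2-G-2,3-dihydro-1-benzofuran-3-carboxylate | COC(OC)c1cc(OC)c2c(c1)[C@H](C(=O)OCC)[C@H](c1ccc(O[Si](C(C)C)(C(C)C)C(C)C)c(OC)c1)O2 | intermediate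
11 | [(2R,3R)-5-(dimethoxymethyl)-7-methoxy-2-G-2,3-dihydro-1-benzofuran-3-yl]methanol | COC(OC)c1cc(OC)c2c(c1)[C@H](CO)[C@H](c1ccc(O[Si](C(C)C)(C(C)C)C(C)C)c(OC)c1)O2 | intermediate
12 | BF-CH(OMe)2 (dimethyl acetal of the BF aldehyde) | COC(OC)c1cc(OC)c2c(c1)[C@H](CO[Si](C(C)C)(C(C)C)C(C)C)[C@H](c1ccc(O[Si](C(C)C)(C(C)C)C(C)C)c(OC)c1)O2 | intermediate
13 | 2-BF-1,3-dithiane | S1CCCSC1c1cc(OC)c2c(c1)[C@H](CO[Si](C(C)C)(C(C)C)C(C)C)[C@H](c1ccc(O[Si](C(C)C)(C(C)C)C(C)C)c(OC)c1)O2 | intermediate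
14 | (5R)-5-[(1R,2S,5R)-menthyloxy]furan-2(5H)-one | O=C1C=C[C@H](O[C@@H]2C[C@H](C)CC[C@H]2C(C)C)O1 | starting material
15 | 2-lithio-2-BF-1,3-dithiane | [Li]C1(SCCCS1)c1cc(OC)c2c(c1)[C@H](CO[Si](C(C)C)(C(C)C)C(C)C)[C@H](c1ccc(O[Si](C(C)C)(C(C)C)C(C)C)c(OC)c1)O2 | intermediate
16 | lithium enolate of (4R,5R)-4-(2-BF-1,3-dithian-2-yl)-5-(Men-oxy)oxolan-2-one | [Li]OC1=C[C@@H](C2(SCCCS2)c2cc(OC)c3c(c2)[C@H](CO[Si](C(C)C)(C(C)C)C(C)C)[C@H](c2ccc(O[Si](C(C)C)(C(C)C)C(C)C)c(OC)c2)O3)[C@H](O[C@@H]2C[C@H](C)CC[C@H]2C(C)C)O1 | intermediate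
17 | (3R,4R,5R)-4-(2-BF-1,3-dithian-2-yl)-3-hydroxy-5-(Men-oxy)oxolan-2-one | O=C1[C@H](O)[C@@H](C2(SCCCS2)c2cc(OC)c3c(c2)[C@H](CO[Si](C(C)C)(C(C)C)C(C)C)[C@H](c2ccc(O[Si](C(C)C)(C(C)C)C(C)C)c(OC)c2)O3)[C@H](O[C@@H]2C[C@H](C)CC[C@H]2C(C)C)O1 | intermediate
18 | dilithium enediolate of 17 | [Li]OC1=C(O[Li])[C@@H](C2(SCCCS2)c2cc(OC)c3c(c2)[C@H](CO[Si](C(C)C)(C(C)C)C(C)C)[C@H](c2ccc(O[Si](C(C)C)(C(C)C)C(C)C)c(OC)c2)O3)[C@H](O[C@@H]2C[C@H](C)CC[C@H]2C(C)C)O1 | intermediate
19 | (3S,4R,5R)-4-(2-BF-1,3-dithian-2-yl)-3-[(G)methyl]-3-hydroxy-5-(Men-oxy)oxolan-2-one | O=C1[C@](O)(Cc2ccc(O[Si](C(C)C)(C(C)C)C(C)C)c(OC)c2)[C@@H](C2(SCCCS2)c2cc(OC)c3c(c2)[C@H](CO[Si](C(C)C)(C(C)C)C(C)C)[C@H](c2ccc(O[Si](C(C)C)(C(C)C)C(C)C)c(OC)c2)O3)[C@H](O[C@@H]2C[C@H](C)CC[C@H]2C(C)C)O1 | intermediate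
20 | (2S,3S)-3-(2-BF-1,3-dithian-2-yl)-2-[(G)methyl]butane-1,2,4-triol | OC[C@](O)(Cc1ccc(O[Si](C(C)C)(C(C)C)C(C)C)c(OC)c1)[C@H](CO)C1(SCCCS1)c1cc(OC)c2c(c1)[C@H](CO[Si](C(C)C)(C(C)C)C(C)C)[C@H](c1ccc(O[Si](C(C)C)(C(C)C)C(C)C)c(OC)c1)O2 | intermediate
21 | (2S,3S)-1-BF-3-[(G)methyl]-3,4-dihydroxy-2-(hydroxymethyl)butan-1-one | OC[C@](O)(Cc1ccc(O[Si](C(C)C)(C(C)C)C(C)C)c(OC)c1)[C@H](CO)C(=O)c1cc(OC)c2c(c1)[C@H](CO[Si](C(C)C)(C(C)C)C(C)C)[C@H](c1ccc(O[Si](C(C)C)(C(C)C)C(C)C)c(OC)c1)O2 | intermediate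
22 | (3S,4S)-5-BF-3-[(G)methyl]-4-(hydroxymethyl)oxolane-3,5-diol (both C5 epimers) | COc1cc(C[C@@]2(O)COC(O)(c3cc(OC)c4c(c3)[C@H](CO[Si](C(C)C)(C(C)C)C(C)C)[C@H](c3ccc(O[Si](C(C)C)(C(C)C)C(C)C)c(OC)c3)O4)[C@H]2CO)ccc1O[Si](C(C)C)(C(C)C)C(C)C | intermediate
23 | (3S,4R,5R)-5-BF-3-[(G)methyl]-4-(hydroxymethyl)oxolan-3-ol | COc1cc(C[C@@]2(O)CO[C@@H](c3cc(OC)c4c(c3)[C@H](CO[Si](C(C)C)(C(C)C)C(C)C)[C@H](c3ccc(O[Si](C(C)C)(C(C)C)C(C)C)c(OC)c3)O4)[C@H]2CO)ccc1O[Si](C(C)C)(C(C)C)C(C)C | intermediate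
24 | (3S,4R,5R)-5-[(2R,3R)-2-(4-hydroxy-3-methoxyphenyl)-3-(hydroxymethyl)-7-methoxy-2,3-dihydro-1-benzofuran-5-yl]-3-[(4-hydroxy-3-methoxyphenyl)methyl]-4-(hydroxymethyl)oxolan-3-ol | COc1cc(C[C@@]2(O)CO[C@@H](c3cc(OC)c4c(c3)[C@H](CO)[C@H](c3ccc(O)c(OC)c3)O4)[C@H]2CO)ccc1O | target

Total step count: 15. Longest linear sequence: 15 steps (1 to 24); the route is linear, with 5, 8 and 14 entering as building blocks and bromide 4 used twice (steps 4 and 12).

Steps most likely to fail

1. Step 14. Hydride delivery may lose its face selectivity, or the Lewis acid may re-ionise the benzylic C5–O bond, epimerise C4 through the enol ether, or let the electron-rich arylmethyl ring capture the cation. The fallback avoids cations altogether. It sets out from 20, which is cyclised under hydroxy dithioketal conditions (AgClO4, NaHCO3, SiO2, 4 Å molecular sieves, MeNO2) to the cyclic S,O-ketal (3S,4S)-5-BF-3-[(G)methyl]-4-(hydroxymethyl)-5-[(3-sulfanylpropyl)sulfanyl]oxolan-3-ol F1. The C5–S bond of F1 is then cleaved homolytically with Ph3SnH and azobisisobutyronitrile in toluene at 100 °C, and the planar C5 radical should take hydrogen from the same open face. The fallback comes back to the route at 23.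

2. Step 12. The hindered dianion may fragment by expelling the dithianyl anion, may be alkylated on oxygen, or may form incompletely. The fallback uses the monoanion of a protected glycolate and sets out from 17. Silylation (Et3SiOTf, 2,6-lutidine, CH2Cl2) gives (3R,4R,5R)-4-(2-BF-1,3-dithian-2-yl)-5-(Men-oxy)-3-(triethylsilyloxy)oxolan-2-one F2. Its potassium enolate (KN(SiMe3)2, THF, −78 °C) is alkylated with 4, again anti to the dithianyl group, to (3S,4R,5R)-4-(2-BF-1,3-dithian-2-yl)-3-[(G)methyl]-5-(Men-oxy)-3-(triethylsilyloxy)oxolan-2-one F3. The triethylsilyl ether is removed with AcOH/THF/H2O, and the fallback comes back at 19.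

3. Step 6. Oxidative addition at the hindered ortho-alkoxy iodide may be slow, and the diazo ester may decompose on the metal before coupling. The fallback sets out from 7 and separates C–C bond formation from diazo formation. A palladium-catalysed Reformatsky-type α-arylation (BrZnCH2CO2Et, Pd(dba)2, P(t-Bu)3, THF, rt) gives ethyl 2-{5-(dimethoxymethyl)-3-methoxy-2-[(G)methoxy]phenyl}acetate F4. Diazo transfer to F4 (4-acetamidobenzenesulfonyl azide, 1,8-diazabicyclo[5.4.0]undec-7-ene, MeCN) comes back at 9.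

Further compounds
F1 | step 14 | (3S,4S)-5-BF-3-[(G)methyl]-4-(hydroxymethyl)-5-[(3-sulfanylpropyl)sulfanyl]oxolan-3-ol | COc1cc(C[C@@]2(O)COC(SCCCS)(c3cc(OC)c4c(c3)[C@H](CO[Si](C(C)C)(C(C)C)C(C)C)[C@H](c3ccc(O[Si](C(C)C)(C(C)C)C(C)C)c(OC)c3)O4)[C@H]2CO)ccc1O[Si](C(C)C)(C(C)C)C(C)C
F2 | step 12 | (3R,4R,5R)-4-(2-BF-1,3-dithian-2-yl)-5-(Men-oxy)-3-(triethylsilyloxy)oxolan-2-one | O=C1[C@H](O[Si](CC)(CC)CC)[C@@H](C2(SCCCS2)c2cc(OC)c3c(c2)[C@H](CO[Si](C(C)C)(C(C)C)C(C)C)[C@H](c2ccc(O[Si](C(C)C)(C(C)C)C(C)C)c(OC)c2)O3)[C@H](O[C@@H]2C[C@H](C)CC[C@H]2C(C)C)O1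
F3 | step 12 | (3S,4R,5R)-4-(2-BF-1,3-dithian-2-yl)-3-[(G)methyl]-5-(Men-oxy)-3-(triethylsilyloxy)oxolan-2-one | O=C1[C@](O[Si](CC)(CC)CC)(Cc2ccc(O[Si](C(C)C)(C(C)C)C(C)C)c(OC)c2)[C@@H](C2(SCCCS2)c2cc(OC)c3c(c2)[C@H](CO[Si](C(C)C)(C(C)C)C(C)C)[C@H](c2ccc(O[Si](C(C)C)(C(C)C)C(C)C)c(OC)c2)O3)[C@H](O[C@@H]2C[C@H](C)CC[C@H]2C(C)C)O1
F4 | step 6 | ethyl 2-{5-(dimethoxymethyl)-3-methoxy-2-[(G)methoxy]phenyl}acetate | CCOC(=O)Cc1cc(C(OC)OC)cc(OC)c1OCc1ccc(O[Si](C(C)C)(C(C)C)C(C)C)c(OC)c1
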